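**Plan**
1. Retrosynthesis: the ring bonds C1–C6 and C4–C5 are cut together as a [4+2] retron. The six-membered ring has its C2=C3 double bond flanked on both sides by oxygen-bearing carbons (C1 and C4), which is a 1,4-dioxygenated butadiene; C5 (fully substituted) and C6 (CH2) are the α-carbon and CH2 of an α-substituted acrolein. The side chain is then cut at C1′–C2′ and at C13′–C14′.
2. Forward: the C18 chain bromide is made by a copper-catalysed sp3–sp3 coupling. 2-Bromoacrolein and (1E,3E)-1,4-diacetoxybutadiene are then joined in a catalytic enantioselective Diels–Alder reaction, which forms the only ring.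
3. The chain Grignard reagent adds to the formyl carbon; bromohydrin, epoxide and hydride opening turn C–Br into the tertiary C5–OH and C1′ into CH2.
4. The cis-4,5-diol is masked as an acetonide, the C1 carbinol is oxidised to the enone, and the acetonide is removed.
5. Stereochemistry: C4 and C5 both come from the Diels–Alder step (absolute sense from the chiral boron Lewis acid, relative sense from the endo rule and the E,E-diene). C5 is inverted once in the epoxide closure, the C1 centre of the adduct is erased by oxidation, and the E-alkene is bought in with (E)-hex-3-en-1-ol.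

Key step: step 4

Remark: ring atoms are numbered as in the ketone name (C1 = C=O, C2=C3, C4 = CHOH, C5 = C(OH)R, C6 = CH2) and chain atoms C1′–C19′. (1E,3E)-Buta-1,3-diene-1,4-diyl diacetate is taken to be a purchasable diene, and the catalyst from natural (S)-tryptophan is assumed to shield the same enal face with this acyclic diene as it does with cyclic dienes.

Step 1
Reactants: 1 (E)-hex-3-en-1-ol
Product: 2 (E)-1-bromohex-3-ene
Conditions: CBr4, PPh3, CH2Cl2, 0 °C
Reagents that add atoms: carbon tetrabromide BrC(Br)(Br)Br
Why: The Appel reaction should convert the primary alcohol into the bromide by SN2 displacement of the alkoxyphosphonium ion without touching the E double bond.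

Step 2
Reactants: 2 (E)-1-bromohex-3-ene; 3 1,12-dibromododecane
Product: 5 (E)-1-bromooctadec-15-ene, via (E)-hex-3-enylmagnesium bromide 4 (not isolated)
Conditions: Mg, THF, 25 °C; then 3 (3 equiv), Li2CuCl4 (3 mol %), THF, −10 → 0 °C
Reagents that add atoms: none
Why: Copper-catalysed coupling of a primary Grignard reagent with a primary alkyl bromide should give the mono-coupled bromide when the dibromide is in excess, and the homoallylic Grignard reagent is used cold and at once so that the E geometry is kept.

Step 3
Reactants: 6 acrolein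
Product: 8 2-bromoprop-2-enal (2-bromoacrolein), via 2,3-dibromopropanal 7 (not isolated)
Conditions: Br2, CH2Cl2, −78 °C; then Et3N, −78 → 0 °C
Reagents that add atoms: bromine BrBr
Why: Bromine addition to the C=C bond followed by E1cB loss of HBr (acidic α-hydrogen, β-bromide) is the standard bromination–dehydrobromination route to the 2-bromo enal.

Step 4
Reactants: 8 2-bromoprop-2-enal; 9 (1E,3E)-buta-1,3-diene-1,4-diyl diacetate
Product: 10 (1R,2R,5R)-1-bromo-1-formylcyclohex-3-ene-2,5-diyl diacetate
Conditions: (4S)-2-butyl-4-(1H-indol-3-ylmethyl)-3-(4-methylphenylsulfonyl)-1,3,2-oxazaborolidin-5-one (10 mol %, pre-formed from N-tosyl-(S)-tryptophan and butylboronic acid), CH2Cl2, −78 → −40 °C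
Reagents that add atoms: none
Why: The boron Lewis acid binds the formyl oxygen of s-cis 2-bromoacrolein and the diene adds in a concerted, asynchronous [4+2] cycloaddition in which the CH2 terminus bonds ahead of the bromine-bearing carbon. The closest known reaction type is the oxazaborolidinone-catalysed enantioselective Diels–Alder addition of 2-haloacroleins to furan, cyclopentadiene and acyclic dienes. The cyclohexene ring is closed suprafacially on both partners, so the two acetoxy carbons (later C1 and C4) should come out cis from the E,E-diene. The quaternary C–Br carbon (later C5) is tied to the neighbouring acetoxy carbon by the endo position of the complexed formyl group (formyl cis, bromine trans to that acetoxy), and the absolute configuration of all three centres follows from the indolyl group of the catalyst shielding one face of the bound enal. Regioselectivity needs no control because both diene termini are alike; the selectivities to be secured are endo over exo and one enal face over the other, and both rest on the Lewis acid complex.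

Step 5
Reactants: 5 (E)-1-bromooctadec-15-ene; 10 (1R,2R,5R)-1-bromo-1-formylcyclohex-3-ene-2,5-diyl diacetate
Product: 12 (1S,2R,5R)-1-bromo-1-[(16E)-1-hydroxynonadec-16-en-1-yl]cyclohex-3-ene-2,5-diyl diacetate as a mixture of carbinol epimers, via (E)-octadec-15-enylmagnesium bromide 11 (not isolated)
Conditions: 5, Mg, THF, 25 °C; then 10 (1.2 equiv of 11), THF, −78 °C; then H2O, −78 → 0 °C
Reagents that add atoms: none
Why: Grignard 1,2-addition to the activated α-bromo aldehyde should be far faster at −78 °C than attack on the two acetates, and the uncontrolled carbinol centre does not matter because it becomes the C1′ methylene in step 7.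

Step 6
Reactants: 12 (1S,2R,5R)-1-bromo-1-[(16E)-1-hydroxynonadec-16-en-1-yl]cyclohex-3-ene-2,5-diyl diacetate
Product: 13 (3R,4R,7R)-2-[(15E)-octadec-15-en-1-yl]-1-oxaspiro[2.5]oct-5-ene-4,7-diyl diacetate as a mixture of epimers at C2 of the oxirane
Conditions: DBU, CH2Cl2, 0 → 25 °C
Reagents that add atoms: none
Why: Intramolecular Williamson closure of the bromohydrin (3-exo-tet, expected to outrun 1,3-acyl transfer) displaces the tertiary bromide from the rear, so the ring carbon is inverted and the new C–O bond lies cis to the neighbouring acetoxy group.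

Step 7
Reactants: 13 (3R,4R,7R)-2-[(15E)-octadec-15-en-1-yl]-1-oxaspiro[2.5]oct-5-ene-4,7-diyl diacetate
Product: 14 (1R,2S,4R)-2-[(16E)-nonadec-16-en-1-yl]cyclohex-5-ene-1,2,4-triol
Conditions: LiBHEt3 (7 equiv), THF, 0 → 40 °C; then H2O
Reagents that add atoms: none
Why: Hydride opening of the trisubstituted epoxide by SN2 attack at its less substituted carbon should give the tertiary alcohol with the ring C–O bond untouched (cis to the C4 oxygen), while the same reagent cleaves both acetates reductively.

Step 8
Reactants: 14 (1R,2S,4R)-2-[(16E)-nonadec-16-en-1-yl]cyclohex-5-ene-1,2,4-triol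
Product: 15 (3aS,5R,7aR)-2,2-dimethyl-3a-[(16E)-nonadec-16-en-1-yl]-3a,4,5,7a-tetrahydro-1,3-benzodioxol-5-ol
Conditions: 2,2-dimethoxypropane, pyridinium 4-toluenesulfonate (5 mol %), CH2Cl2, 25 °C
Reagents that add atoms: 2,2-dimethoxypropane COC(C)(C)OC
Why: Acid-catalysed transketalisation under thermodynamic control should give the cis-fused five-membered acetonide of the only cis-1,2-diol (C4/C5) and leave the C1 carbinol free.

Step 9
Reactants: 15 (3aS,5R,7aR)-2,2-dimethyl-3a-[(16E)-nonadec-16-en-1-yl]-3a,4,5,7a-tetrahydro-1,3-benzodioxol-5-ol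
Product: 16 (3aS,7aR)-2,2-dimethyl-3a-[(16E)-nonadec-16-en-1-yl]-3a,7a-dihydro-1,3-benzodioxol-5(4H)-one
Conditions: Dess–Martin periodinane, CH2Cl2, 0 → 25 °C
Reagents that add atoms: none
Why: Dess–Martin oxidation of the secondary allylic alcohol should give the enone under near-neutral conditions that spare the acetonide and both alkenes, and it removes the C1 stereocentre that is no longer needed.

Step 10
Reactants: 16 (3aS,7aR)-2,2-dimethyl-3a-[(16E)-nonadec-16-en-1-yl]-3a,7a-dihydro-1,3-benzodioxol-5(4H)-one
Product: 17 (4R,5S)-4,5-dihydroxy-5-[(16E)-nonadec-16-en-1-yl]cyclohex-2-en-1-one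
Conditions: AcOH/H2O/THF (3:1:1), 25 °C
Reagents that add atoms: none
Why: Mild acid-catalysed acetal hydrolysis should free the cis-diol without breaking either C–O bond to the ring, and base is avoided because the β-hydroxy ketone would eliminate.

**Compound list**
1 | (E)-hex-3-en-1-ol | CC/C=C/CCO | starting material
2 | (E)-1-bromohex-3-ene | CC/C=C/CCBr | intermediate
3 | 1,12-dibromododecane | BrCCCCCCCCCCCCBr | starting material
4 | (E)-hex-3-enylmagnesium bromide | CC/C=C/CC[Mg]Br | intermediate
5 | (E)-1-bromooctadec-15-ene | CC/C=C/CCCCCCCCCCCCCCBr | intermediate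
6 | acrolein | C=CC=O | starting material
7 | 2,3-dibromopropanal | O=CC(Br)CBr | intermediate
8 | 2-bromoprop-2-enal | C=C(Br)C=O | intermediate
9 | (1E,3E)-buta-1,3-diene-1,4-diyl diacetate | CC(=O)O/C=C/C=C/OC(C)=O | starting material
10 | (1R,2R,5R)-1-bromo-1-formylcyclohex-3-ene-2,5-diyl diacetate | O=C[C@@]1(Br)C[C@@H](OC(C)=O)C=C[C@H]1OC(C)=O | intermediate
11 | (E)-octadec-15-enylmagnesium bromide | CC/C=C/CCCCCCCCCCCCCC[Mg]Br | intermediate
12 | (1S,2R,5R)-1-bromo-1-[(16E)-1-hydroxynonadec-16-en-1-yl]cyclohex-3-ene-2,5-diyl diacetate (carbinol epimers) | CC/C=C/CCCCCCCCCCCCCCC(O)[C@@]1(Br)C[C@@H](OC(C)=O)C=C[C@H]1OC(C)=O | intermediate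
13 | (3R,4R,7R)-2-[(15E)-octadec-15-en-1-yl]-1-oxaspiro[2.5]oct-5-ene-4,7-diyl diacetate (C2 epimers) | CC/C=C/CCCCCCCCCCCCCCC1O[C@]12C[C@@H](OC(C)=O)C=C[C@H]2OC(C)=O | intermediate
14 | (1R,2S,4R)-2-[(16E)-nonadec-16-en-1-yl]cyclohex-5-ene-1,2,4-triol | CC/C=C/CCCCCCCCCCCCCCC[C@]1(O)C[C@@H](O)C=C[C@H]1O | intermediate
15 | (3aS,5R,7aR)-2,2-dimethyl-3a-[(16E)-nonadec-16-en-1-yl]-3a,4,5,7a-tetrahydro-1,3-benzodioxol-5-ol | CC/C=C/CCCCCCCCCCCCCCC[C@]12C[C@@H](O)C=C[C@H]1OC(C)(C)O2 | intermediate
16 | (3aS,7aR)-2,2-dimethyl-3a-[(16E)-nonadec-16-en-1-yl]-3a,7a-dihydro-1,3-benzodioxol-5(4H)-one | CC/C=C/CCCCCCCCCCCCCCC[C@]12CC(=O)C=C[C@H]1OC(C)(C)O2 | intermediate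
17 | (4R,5S)-4,5-dihydroxy-5-[(16E)-nonadec-16-en-1-yl]cyclohex-2-en-1-one | CC/C=C/CCCCCCCCCCCCCCC[C@]1(O)CC(=O)C=C[C@H]1O | target

Total step count: 10. Longest linear sequence: 8 steps (steps 1, 2, 5–10, or equally steps 3–10).

**Steps most likely to fail**

Step 4. The ester carbonyls of the diene may compete with the enal for the boron Lewis acid, so turnover slows, the reaction has to be run warmer, and the discrimination between the two enal faces (and between endo and exo) erodes. Fallback: the source of absolute configuration is changed from catalysis to resolution. Setting out from 8 and 9, the cycloaddition is run without the chiral catalyst (ZnCl2, CH2Cl2, 0 °C, or toluene at 50 °C with a radical inhibitor), where the endo rule should still set the relative configuration. The racemate is then separated by preparative chromatography on a chiral stationary phase. The unwanted enantiomer (1S,2S,5S)-1-bromo-1-formylcyclohex-3-ene-2,5-diyl diacetate F1 is discarded and the route is rejoined at 10.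

Step 7. Hydride delivery to the hindered secondary oxirane carbon next to the quaternary centre may be slow, so that base-induced isomerisation of the epoxide or incomplete opening competes. Fallback: the chain is attached by opening an unhindered terminal epoxide instead. Setting out from 10:
- The aldehyde is reduced (NaBH4, MeOH/THF, −40 °C) to (1S,2R,5R)-1-bromo-1-(hydroxymethyl)cyclohex-3-ene-2,5-diyl diacetate F2.
- DBU closes this, with the same inversion, to (3R,4R,7R)-1-oxaspiro[2.5]oct-5-ene-4,7-diyl diacetate F3.
- Grignard reagent 11 (1.2 equiv) with CuI (10 mol %) in THF at −40 °C opens the oxirane at its CH2 carbon to give (1R,2S,4R)-2-hydroxy-2-[(16E)-nonadec-16-en-1-yl]cyclohex-5-ene-1,4-diyl diacetate F4.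
- Methanolysis (K2CO3, MeOH, 0 °C) rejoins the route at 14.

Step 10. Acid may trigger dehydration of the tertiary β-hydroxy ketone and then aromatisation to a 3-alkylphenol before the acetonide is fully cleaved. Fallback: protection is avoided altogether. Setting out from 14, the less hindered allylic carbinol at C1 is oxidised selectively with a hindrance-sensitive oxidant (2,2,6,6-tetramethylpiperidin-1-oxyl with PhI(OAc)2, or activated MnO2, CH2Cl2, 25 °C); the C4 carbinol next to the quaternary centre should react more slowly. This comes back to the route directly at 17 and no acid step is needed.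

**Further compounds**
F1 | step 4 | (1S,2S,5S)-1-bromo-1-formylcyclohex-3-ene-2,5-diyl diacetate | O=C[C@]1(Br)C[C@H](OC(C)=O)C=C[C@@H]1OC(C)=O
F2 | step 7 | (1S,2R,5R)-1-bromo-1-(hydroxymethyl)cyclohex-3-ene-2,5-diyl diacetate | OC[C@@]1(Br)C[C@@H](OC(C)=O)C=C[C@H]1OC(C)=O
F3 | step 7 | (3R,4R,7R)-1-oxaspiro[2.5]oct-5-ene-4,7-diyl diacetate | C1O[C@]12C[C@@H](OC(C)=O)C=C[C@H]2OC(C)=O
F4 | step 7 | (1R,2S,4R)-2-hydroxy-2-[(16E)-nonadec-16-en-1-yl]cyclohex-5-ene-1,4-diyl diacetate | CC/C=C/CCCCCCCCCCCCCCC[C@]1(O)C[C@@H](OC(C)=O)C=C[C@H]1OC(C)=O
F0 | step 10 | none | none
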